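The ratio of last to first target reading, 0.794 in Thursday's run and 0.623 in Monday's, opened the meeting on the new flasks.

| setting | Thursday's | Monday's | Wednesday's | zeta | gamma | delta |
|---|---|---|---|---|---|---|
| substrate | 0.068 M | 0.068 M | 0.068 M | 0.068 M | 0.068 M | 0.068 M |
| coupling partner | 1.3 equiv | 2.1 equiv | 0.95 equiv | 0.950 equiv | 0.950 equiv | 0.950 equiv |
| free catalyst | 0.05 mol% | 0.05 mol% | 0.025 mol% | 0.05 mol% | 0.05 mol% | 0.05 mol% |
| temperature | −15 °C | −4 °C | −15 °C | 0 °C | −20 °C |  |
| remark | run made earlier | run made earlier | run made earlier |  |  | at −20 °C until 6.0 min, from then on at 0 °C |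
| time |  |  |  | 30 min | 30 min | 30 min |

| run | time / min | target / % |
|---|---|---|
| Thursday's | 3.00 | 44.6 |
| Thursday's | 6.00 | 43.4 |
| Thursday's | 15.0 | 39.9 |
| Thursday's | 40.0 | 35.4 |
| Monday's | 1.33 | 45.3 |
| Monday's | 3.00 | 43.4 |
| Monday's | 8.00 | 36.0 |
| Monday's | 20.0 | 28.2 |
| Wednesday's | 5.00 | 38.4 |
| Wednesday's | 12.0 | 36.6 |
| Wednesday's | 25.0 | 33.5 |
| Wednesday's | 40.0 | 31.9 |

(standard deviation of a reading: 0.5 percentage points)

- the numbers in the tables scatter by 0.5 percentage points (one standard deviation)
- steps under discussion: free catalyst + target -> spent catalyst; substrate + coupling partner <-> target; coupling partner + target -> over-reaction product; substrate + coupling partner <-> isomer of the product; target + free catalyst <-> isomer of the product + free catalyst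

1. which flask leads in amount of target, in percent of the substrate charged ("all alike" within 1.5 percentage points) (zeta / gamma / delta / all alike)
2. how much target is there at the end, in percent of the substrate charged: zeta
3. how much target is there at the end, in percent of the substrate charged: gamma
4. how much target is there at the end, in percent of the substrate charged: delta

The forecaster put gamma in the lead, with 33% there, 26% in zeta and 26.5% in delta, and read Wednesday's fall as “about half as fast with half the catalyst”.

I, taking the minutes, objected to comparing the raw ratios. Monday's run carried more partner, and the step coupling partner + target -> over-reaction product runs with c(coupling partner). I proposed the specific fade: the pseudo-first-order constant of target between first and last reading, divided by the equivalents of partner not held in target, taken as charge less mean target. Wednesday's run, with the partner charge of these flasks, gives 0.00885 min⁻¹ per equivalent at −15 °C. Thursday's gives 0.00694 min⁻¹, lower despite twice the catalyst, and there I differ from the forecast. Monday's value over Thursday's is a factor of 2.11 between −15 °C and −4 °C.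

The chair asked where the fade starts. Wednesday's first reading, run back to zero time, gives 39.4%.

Partner not held in target depends on the answer, so I went round twice, first with Wednesday's start in each new flask, then with the mean of start and first answer. Scaling that factor by degrees, for gamma, at 0.00630 min⁻¹, that is 35.5%, then 35.4%. For zeta, at 0.0245 min⁻¹, it is 26.2%, then 24.9%. Delta, each constant held for its own minutes, comes to 26.7%. These are my numbers, not the forecast's, and they too put gamma ahead.

The flasks give 23.2% in zeta, 36.6% in gamma and 24.3% in delta, and gamma leads.

    free catalyst + target → spent catalyst (k = 4.41 L mol⁻¹ min⁻¹, Ea = 38.0 kJ mol⁻¹)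
    substrate + coupling partner ⇌ target (K = 67.0 L mol⁻¹, k = 21.1 L mol⁻¹ min⁻¹, Ea = 36.0 kJ mol⁻¹, ΔH = −17.0 kJ mol⁻¹)
    coupling partner + target → over-reaction product (k = 0.192 L mol⁻¹ min⁻¹, Ea = 46.0 kJ mol⁻¹)
    substrate + coupling partner ⇌ isomer of the product (K = 47.5 L mol⁻¹, k = 10.1 L mol⁻¹ min⁻¹, Ea = 42.0 kJ mol⁻¹, ΔH = −11.0 kJ mol⁻¹)
    target + free catalyst ⇌ isomer of the product + free catalyst, rate k5*[free catalyst]*[target] forward; the back reaction follows from the equilibrium constant (k = 1200 L mol⁻¹ min⁻¹, Ea = 42.0 kJ mol⁻¹)
    (constants at −20 °C)

In gamma at 30.0 min, substrate and coupling partner exchange with the isomer of the product with a relaxation half-life, by that step alone, of 1.14 min, far shorter than the 3.59 h of target with isomer of the product by its own step. That longer half-life is long against the 30 min of gamma. The specific fade gave 35.4% for gamma; carried to the neighbour flask like gamma at −5 °C, it is 0.0175 min⁻¹ and gives 28.7%, and that flask holds 26.8%.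

All runs were computed for an exercise; the scatter is artificial.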